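**Plan**
- **Cuts:** C5–H goes back to C5–Cl, a temporary regiocontrol group. Ring C is then cut at O1–C8a and C4–C4a together. Further back come C3–C4 (carbomethoxylation), the C2 carbinol (from a ketone) and the furan ring (alkyne coupling and cyclisation).
- **Enabling feature:** C8a and C4a are neighbouring carbons of ring A. C8a carries the ether oxygen O1 and C4a carries the C4 carbonyl carbon. An aryne keeps this ortho O/acyl pair when an alkoxide adds to one end of the triple bond and the aryl anion at the other end acylates on a tethered ester.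
- **Forward order:** the benzofuran is made first (step 1) and the C2–C3–C4 chain is completed (step 2). Ring A enters as 3-chloro-5-methoxybenzyne, ring C closes last (step 7), and chlorine is removed (step 8).
- **Stereochemistry:** the only stereocentre, C2 (S), is set by catalyst-controlled asymmetric transfer hydrogenation of β-keto ester 6 (step 3). Its C–O bond is never broken afterwards.

Key step: step 7

Remark: flavanone numbering (O1, C2, C3, C4, C4a, C5–C8, C8a) is used for the chromanone part, and the stereocentre written in the target SMILES works out as (2S).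

Step 1
Reactants: 1 1-(4-hydroxy-3-iodophenyl)ethanone; 2 4-ethynylanisole
Product: 4 1-[2-(4-methoxyphenyl)benzofuran-5-yl]ethanone, via alkynylphenol 3 (not isolated)
Conditions: PdCl2(PPh3)2 (2 mol %), CuI (4 mol %), Et3N, DMF, rt → 70 °C, N2
Reagents that add atoms: none
Why: Sonogashira coupling at the C–I bond gives o-alkynylphenol 3, whose phenol (made more acidic by the para acetyl group) adds across the metal-activated alkyne in a 5-endo-dig heteroannulation in the same pot, a standard entry to 2-arylbenzofurans.

Step 2
Reactants: 4 1-[2-(4-methoxyphenyl)benzofuran-5-yl]ethanone; 5 dimethyl carbonate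
Product: 6 methyl 3-[2-(4-methoxyphenyl)benzofuran-5-yl]-3-oxopropanoate
Conditions: NaH (2.2 equiv), (MeO)2CO (5 equiv), THF, reflux; AcOH quench
Reagents that add atoms: none
Why: Claisen-type carbomethoxylation of the methyl ketone enolate with the non-enolisable carbonate is driven forward by deprotonation of the β-keto ester formed and installs the carbon that becomes C4.

Step 3
Reactants: 6 methyl 3-[2-(4-methoxyphenyl)benzofuran-5-yl]-3-oxopropanoate
Product: 7 methyl (S)-3-hydroxy-3-[2-(4-methoxyphenyl)benzofuran-5-yl]propanoate
Conditions: RuCl[(S,S)-TsDPEN](p-cymene) (1 mol %), HCO2H–Et3N (5:2), DMF, 40 °C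
Reagents that add atoms: none
Why: In this Noyori–Ikariya asymmetric transfer hydrogenation the Ru–H/N–H pair delivers hydride and proton through an outer-sphere six-membered transition state with the aryl group under the η6-cymene (CH/π contact), so the (S,S) catalyst should give the (S) benzylic alcohol as it does with acetophenone, formic acid makes the reduction irreversible, and recrystallisation should raise the enantiomeric purity if needed.

Step 4
Reactants: 7 methyl (S)-3-hydroxy-3-[2-(4-methoxyphenyl)benzofuran-5-yl]propanoate
Product: 8 methyl (S)-3-[2-(4-methoxyphenyl)benzofuran-5-yl]-3-(trimethylsilyloxy)propanoate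
Conditions: TMSCl, imidazole, CH2Cl2, 0 °C; filtration through Et3N-deactivated silica
Reagents that add atoms: chlorotrimethylsilane, C[Si](C)(C)Cl
Why: Standard O-silylation with a base too weak to cause β-elimination leaves C2 untouched, and the trimethylsilyl ether is chosen because fluoride should cleave it at least as fast as the aryl–silicon bond of the aryne precursor.

Step 5
Reactants: 9 2-chloro-4-methoxyphenol
Product: 10 2-bromo-6-chloro-4-methoxyphenol
Conditions: NBS (1.0 equiv), i-Pr2NH (10 mol %), CH2Cl2, 0 °C
Reagents that add atoms: N-bromosuccinimide, O=C1CCC(=O)N1Br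
Why: Electrophilic aromatic bromination is steered by the free phenol, the stronger donor, whose para and one ortho position are blocked, so the amine-catalysed ortho-bromination protocol should place bromine at C6 only.

Step 6
Reactants: 10 2-bromo-6-chloro-4-methoxyphenol
Product: 14 2-chloro-4-methoxy-6-(trimethylsilyl)phenyl trifluoromethanesulfonate, via silyl ether 11 (not isolated), via aryllithium 12 (not isolated), via lithium phenoxide 13 (not isolated)
Conditions: HMDS, THF, reflux, volatiles off; n-BuLi, THF, −78 °C; Tf2O, −78 °C → rt
Reagents that add atoms: hexamethyldisilazane, C[Si](C)(C)N[Si](C)(C)C; trifluoromethanesulfonic anhydride, O=S(=O)(OS(=O)(=O)C(F)(F)F)C(F)(F)F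
Why: This is the established one-flask route to o-silylaryl triflates, namely O-silylation, bromine–lithium exchange (lithium ends up meta to chlorine, so no aryne can form), 1,3 O→C silyl shift (retro-Brook rearrangement) and capture of the phenoxide with triflic anhydride.

Step 7
Reactants: 8 methyl (S)-3-[2-(4-methoxyphenyl)benzofuran-5-yl]-3-(trimethylsilyloxy)propanoate; 14 2-chloro-4-methoxy-6-(trimethylsilyl)phenyl trifluoromethanesulfonate
Product: 18 (S)-5-chloro-7-methoxy-2-[2-(4-methoxyphenyl)benzofuran-5-yl]chroman-4-one, via alkoxide 15 (not isolated), via aryne 16 (not isolated), via aryl anion 17 (not isolated)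
Conditions: 14 (1.3 equiv), Bu4N[Ph3SiF2] (TBAT, 1.1 equiv, THF solution added over 4 h), THF (0.03 M), 0 °C → rt; AcOH quench at 0 °C
Reagents that add atoms: none
Why: Proposed new method: fluoride removes the O-silyl group of 8 to give alkoxide 15 and attacks the C-silyl group of 14 with loss of triflate to give aryne 16; 15 adds to the aryne carbon remote from chlorine (O1–C8a), and aryl anion 17, which meets no proton donor in the aprotic medium, attacks the tethered ester carbonyl and expels methoxide (C4–C4a). The closest known reaction type is the fluoride-mediated annulation of salicylate esters with o-silylaryl triflates to xanthones (addition of an O-nucleophile to the aryne, then intramolecular acyl substitution), extended here from a phenoxide to a secondary benzylic alkoxide released from its silyl ether. Ring C closes in the 6-exo-trig mode, C4a attacking C4 within the chain C4a–C8a–O1–C2–C3–C4. No stereocentre is formed; C2 keeps the (S) configuration of 8 because its C–O and C–H bonds are not touched and the carbonyl stays at the ester level until ring C exists. The selectivity needed is the orientation of addition to an unsymmetrical aryne, and it is secured by the chlorine at the future C5, whose inductive effect distorts the triple bond so that the nucleophile enters at the far carbon and the charge builds up beside chlorine, which outweighs the small opposite bias of the methoxy group. Because the flavanone would open and racemise in base, fluoride is fed slowly and kept below the amount of 14, so that each methoxide released is bound by silicon of 14 or 8 as MeOSiMe3 while it launches the next aryne or alkoxide, and the mixture ends without free base.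

Step 8
Reactants: 18 (S)-5-chloro-7-methoxy-2-[2-(4-methoxyphenyl)benzofuran-5-yl]chroman-4-one
Product: 19 (S)-7-methoxy-2-[2-(4-methoxyphenyl)benzofuran-5-yl]chroman-4-one
Conditions: Pd(OAc)2 (3 mol %), JohnPhos (6 mol %), HCO2Na (2 equiv), MeOH–THF, 50 °C
Reagents that add atoms: none
Why: In this palladium-catalysed transfer hydrodechlorination the electron-rich monophosphine Pd(0) inserts into the C5–Cl bond activated by the ortho carbonyl, formate replaces chloride, and decarboxylation followed by reductive elimination gives C5–H, with formate as hydride source and only weak base, so the benzylic C2–O1 bond, the ketone, the benzofuran and the configuration at C2 should be left alone.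

**Compound list**
1 | 1-(4-hydroxy-3-iodophenyl)ethanone | CC(=O)c1ccc(O)c(I)c1 | starting material
2 | 4-ethynylanisole | C#Cc1ccc(OC)cc1 | starting material
3 | 1-{4-hydroxy-3-[(4-methoxyphenyl)ethynyl]phenyl}ethanone | COc1ccc(C#Cc2cc(C(C)=O)ccc2O)cc1 | intermediate
4 | 1-[2-(4-methoxyphenyl)benzofuran-5-yl]ethanone | COc1ccc(-c2cc3cc(C(C)=O)ccc3o2)cc1 | intermediate
5 | dimethyl carbonate | COC(=O)OC | starting material
6 | methyl 3-[2-(4-methoxyphenyl)benzofuran-5-yl]-3-oxopropanoate | COc1ccc(-c2cc3cc(C(=O)CC(=O)OC)ccc3o2)cc1 | intermediate
7 | methyl (S)-3-hydroxy-3-[2-(4-methoxyphenyl)benzofuran-5-yl]propanoate | COc1ccc(-c2cc3cc([C@@H](O)CC(=O)OC)ccc3o2)cc1 | intermediate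
8 | methyl (S)-3-[2-(4-methoxyphenyl)benzofuran-5-yl]-3-(trimethylsilyloxy)propanoate | COc1ccc(-c2cc3cc([C@@H](O[Si](C)(C)C)CC(=O)OC)ccc3o2)cc1 | intermediate
9 | 2-chloro-4-methoxyphenol | COc1ccc(O)c(Cl)c1 | starting material
10 | 2-bromo-6-chloro-4-methoxyphenol | COc1cc(Cl)c(O)c(Br)c1 | intermediate
11 | (2-bromo-6-chloro-4-methoxyphenoxy)trimethylsilane | COc1cc(Cl)c(O[Si](C)(C)C)c(Br)c1 | intermediate
12 | [3-chloro-5-methoxy-2-(trimethylsilyloxy)phenyl]lithium | COc1cc(Cl)c(O[Si](C)(C)C)c([Li])c1 | intermediate
13 | lithium 2-chloro-4-methoxy-6-(trimethylsilyl)phenoxide | COc1cc(Cl)c([O-])c([Si](C)(C)C)c1.[Li+] | intermediate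
14 | 2-chloro-4-methoxy-6-(trimethylsilyl)phenyl trifluoromethanesulfonate | COc1cc(Cl)c(OS(=O)(=O)C(F)(F)F)c([Si](C)(C)C)c1 | intermediate
15 | tetrabutylammonium (S)-3-methoxy-1-[2-(4-methoxyphenyl)benzofuran-5-yl]-3-oxopropan-1-olate | COc1ccc(-c2cc3cc([C@@H]([O-])CC(=O)OC)ccc3o2)cc1.CCCC[N+](CCCC)(CCCC)CCCC | intermediate
16 | 3-chloro-5-methoxybenzyne (1-chloro-5-methoxy-2,3-didehydrobenzene) | COC1=CC#CC(Cl)=C1 | intermediate
17 | tetrabutylammonium salt of methyl (S)-3-(3-chloro-5-methoxyphenoxy)-3-[2-(4-methoxyphenyl)benzofuran-5-yl]propanoate, carbanionic at C2 of the phenoxy ring | COc1ccc(-c2cc3cc([C@@H](Oc4cc(OC)cc(Cl)[c-]4)CC(=O)OC)ccc3o2)cc1.CCCC[N+](CCCC)(CCCC)CCCC | intermediate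
18 | (S)-5-chloro-7-methoxy-2-[2-(4-methoxyphenyl)benzofuran-5-yl]chroman-4-one | COc1ccc(-c2cc3cc([C@@H]4CC(=O)c5c(Cl)cc(OC)cc5O4)ccc3o2)cc1 | intermediate
19 | (S)-7-methoxy-2-[2-(4-methoxyphenyl)benzofuran-5-yl]chroman-4-one | COc1ccc(-c2cc3cc([C@@H]4CC(=O)c5ccc(OC)cc5O4)ccc3o2)cc1 | target

**Step count**
Total step count: 8. Longest linear sequence: 6 steps (1, 2, 3, 4, 7, 8).

**Steps most likely to fail**

1. **Step 7.**
   - Risk at the alkoxide stage: the freed alkoxide may undergo β-elimination, retro-aldol cleavage (with loss of configurational integrity) or attack on the ester of a second molecule before it meets the aryne.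
   - Risk at the aryl-anion stage: the anion may abstract the acidic C3 proton through a six-membered transition state, or lose chloride, instead of acylating.
   - Risk after closure: base-induced opening of ring C would racemise C2.
   - Fallback (known chemistry, forming O1–C2 by substitution instead of O1–C8a): it sets out from 6 and returns at 19. Transfer hydrogenation of 6 with the (R,R)-configured catalyst should give methyl (R)-3-hydroxy-3-[2-(4-methoxyphenyl)benzofuran-5-yl]propanoate F1. Treatment with MeNH(OMe)·HCl and i-PrMgCl in THF converts it into the Weinreb amide (R)-3-hydroxy-N-methoxy-3-[2-(4-methoxyphenyl)benzofuran-5-yl]-N-methylpropanamide F2. Mitsunobu etherification with commercial 2-bromo-5-methoxyphenol (PPh3, DIAD, toluene, 0 °C) proceeds with inversion, which is why the (R) alcohol is used. It gives (S)-3-(2-bromo-5-methoxyphenoxy)-N-methoxy-3-[2-(4-methoxyphenyl)benzofuran-5-yl]-N-methylpropanamide F3. Bromine–lithium exchange (n-BuLi, THF, −78 °C) then triggers a Parham-type cyclisation onto the Weinreb amide and gives 19 directly, with no chlorine to remove.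

2. **Step 8.**
   - Risk: oxidative addition may be slow enough to demand higher temperature. Reversible E1cB opening of ring C (racemisation) or hydrogenolysis of the benzylic C2–O1 bond could then set in.
   - Fallback (a redox detour that removes the racemisation pathway while chlorine is taken off): it sets out from 18 and returns at 19. Reduction with NaBH4/CeCl3 in MeOH–THF at 0 °C should give mainly the 2,4-cis alcohol (2S,4S)-5-chloro-7-methoxy-2-[2-(4-methoxyphenyl)benzofuran-5-yl]chroman-4-ol F4. The configuration at C4 is of no consequence. Without a carbonyl the ring cannot open, so the same palladium/formate system can be run hot (DMF, 90 °C). This gives (2S,4S)-7-methoxy-2-[2-(4-methoxyphenyl)benzofuran-5-yl]chroman-4-ol F5. Dess–Martin oxidation in CH2Cl2 restores the ketone of 19.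

3. **Step 6.**
   - Risk: the O→C silyl migration may stay incomplete, the aryllithium may be protonated, or triflation of the doubly ortho-substituted lithium phenoxide may be sluggish.
   - Fallback (intermolecular C-silylation, with the phenol isolated and triflated separately): it sets out from 10 and returns at 14. Double lithiation of 10 (n-BuLi, 2.1 equiv, Et2O, −78 → 0 °C) and quenching with excess TMSCl should give [3-chloro-5-methoxy-2-(trimethylsilyloxy)phenyl]trimethylsilane F6. Selective methanolysis of the O–Si bond (K2CO3, MeOH, 0 °C) gives 2-chloro-4-methoxy-6-(trimethylsilyl)phenol F7. This phenol is purified and converted into 14 with Tf2O and pyridine in CH2Cl2 at 0 °C.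

**Further compounds**
F1 | step 7 | methyl (R)-3-hydroxy-3-[2-(4-methoxyphenyl)benzofuran-5-yl]propanoate | COc1ccc(-c2cc3cc([C@H](O)CC(=O)OC)ccc3o2)cc1
F2 | step 7 | (R)-3-hydroxy-N-methoxy-3-[2-(4-methoxyphenyl)benzofuran-5-yl]-N-methylpropanamide | COc1ccc(-c2cc3cc([C@H](O)CC(=O)N(C)OC)ccc3o2)cc1
F3 | step 7 | (S)-3-(2-bromo-5-methoxyphenoxy)-N-methoxy-3-[2-(4-methoxyphenyl)benzofuran-5-yl]-N-methylpropanamide | COc1ccc(-c2cc3cc([C@@H](Oc4cc(OC)ccc4Br)CC(=O)N(C)OC)ccc3o2)cc1
F4 | step 8 | (2S,4S)-5-chloro-7-methoxy-2-[2-(4-methoxyphenyl)benzofuran-5-yl]chroman-4-ol | COc1ccc(-c2cc3cc([C@@H]4C[C@H](O)c5c(Cl)cc(OC)cc5O4)ccc3o2)cc1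
F5 | step 8 | (2S,4S)-7-methoxy-2-[2-(4-methoxyphenyl)benzofuran-5-yl]chroman-4-ol | COc1ccc(-c2cc3cc([C@@H]4C[C@H](O)c5ccc(OC)cc5O4)ccc3o2)cc1
F6 | step 6 | [3-chloro-5-methoxy-2-(trimethylsilyloxy)phenyl]trimethylsilane | COc1cc(Cl)c(O[Si](C)(C)C)c([Si](C)(C)C)c1
F7 | step 6 | 2-chloro-4-methoxy-6-(trimethylsilyl)phenol | COc1cc(Cl)c(O)c([Si](C)(C)C)c1
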